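**Retrosynthetic overview**

1. The pyranone ring of the target is made last, by acid-mediated ring expansion of a five-membered 1-oxaspiro ring (dienone–phenol rearrangement with 1,2-acyl shift); the same event restores the benzene ring and sets the C6 hydroxyl free.
2. Enabling feature: in the 1-oxaspiro[4.5]deca-6,9-diene-4,8-dione precursor the spiro carbon C5 of the cyclohexadienone ring carries both the ether oxygen O1 (whose lone pair takes up the positive charge left behind) and the acyl carbon C4 (high migratory aptitude); bromine on C7 steers the shift to C10.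
3. The spiro ring comes from oxidative dearomatisation of a para-acylphenol, whose tertiary β-hydroxyl adds to the ipso carbon (O1–C5 bond).
4. The acylphenol comes from benzylic oxidation after a double Markovnikov hydration of the Heck adduct of (S)-linalool and 2-bromo-4-iodophenol; the linalool carbinol carbon becomes C2 of the target and none of its bonds is ever broken.
5. Order of rings: benzene ring (bought) → five-membered spiro ring (benzene ring dearomatised) → six-membered pyranone ring (ring expansion, benzene ring restored).

Key step: step 5

Assumption: (S)-(+)-linalool of high enantiomeric purity is taken as a purchasable terpene; its carbinol carbon becomes C2 of the target without any change.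

Step 1
Reactants: 1 (S)-(+)-linalool [(3S)-3,7-dimethylocta-1,6-dien-3-ol]; 2 2-bromo-4-iodophenol
Product: 3 2-bromo-4-[(1E,3S)-3-hydroxy-3,7-dimethylocta-1,6-dien-1-yl]phenol
Conditions: Pd(OAc)2 (3 mol %), n-Bu4NCl, NaHCO3, DMF, 50 °C
Reagents that add atoms: none
Why: Mizoroki–Heck coupling under ligand-free phase-transfer conditions should engage only the carbon–iodine bond of 2 and the monosubstituted vinyl group of 1, and since the carbinol carbon bears no hydrogen the β-hydride elimination can only give the (E)-styrene, so no stereocentre is set and no bond to the (S)-carbinol carbon is touched.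

Step 2
Reactants: 3
Product: 4 2-bromo-4-[(3S)-1,3,7-trihydroxy-3,7-dimethyloctyl]phenol (both C1 epimers)
Conditions: Co(acac)2 (20 mol %), PhSiH3, O2 (1 atm), THF/2-propanol, rt
Reagents that add atoms: dioxygen, O=O
Why: Mukaiyama hydration (hydrogen-atom transfer from a cobalt hydride to the alkene, capture of the carbon radical by O2, reduction of the peroxide by the silane) puts the hydroxyl group on the carbon that forms the more stable radical, so the styrenyl alkene is hydrated at the benzylic C1 and the trisubstituted alkene at the tertiary C7 in one operation, the benzylic stereocentre forming without control (it is removed in step 3) and the (3S) centre not being involved.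

Step 3
Reactants: 4
Product: 5 (3S)-1-(3-bromo-4-hydroxyphenyl)-3,7-dihydroxy-3,7-dimethyloctan-1-one
Conditions: activated MnO2 (excess), EtOAc, rt
Reagents that add atoms: none
Why: Benzylic alcohol oxidation with MnO2 should convert both C1 epimers into the one aryl ketone, while the two tertiary alcohols cannot be oxidised and the neutral conditions spare the phenol and avoid retro-aldol cleavage of the β-hydroxy ketone.

Step 4
Reactants: 5
Product: 6 (2S)-7-bromo-2-(4-hydroxy-4-methylpentyl)-2-methyl-1-oxaspiro[4.5]deca-6,9-diene-4,8-dione (both C5 epimers)
Conditions: PhI(OAc)2 (1.1 equiv), (CF3)2CHOH, 0 °C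
Reagents that add atoms: none
Why: Hypervalent-iodine oxidative dearomatisation of the phenol (spiro-etherification), in which after ligand exchange at iodine the tertiary C3 hydroxyl adds to the para (ipso) carbon in a 5-exo closure as PhI leaves, is the same ipso-etherification by which para-hydroxyaryl ketones are turned into grisan-type spirodienones; the (S) centre, now C2, is untouched and the spiro centre C5 forms without control, which is of no consequence because it becomes an sp2 carbon in step 5.

Step 5
Reactants: 6
Product: 8 (2S)-7-bromo-6-hydroxy-2-(4-hydroxy-4-methylpentyl)-2-methylchroman-4-one (the target), via tertiary trifluoroacetate 7 (not isolated)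
Conditions: CF3CO2H (neat), 0 °C → rt; then aq. NaHCO3/MeOH, rt
Reagents that add atoms: trifluoroacetic acid, OC(=O)C(F)(F)F (its acyl group is carried by 7 only and leaves again in the work-up)
Why: Dienone–phenol rearrangement with 1,2-acyl shift: protonation of the C8 carbonyl of the cross-conjugated dienone gives a hydroxycyclohexadienyl cation, the acyl carbon C4 moves with its bonding electrons from the spiro carbon C5 to the neighbouring cationic carbon C10, the charge left on C5 is taken up by the lone pair of O1, and loss of the proton from C10 restores the benzene ring with the former C8 oxygen as the free C6 phenol. The closest known reaction type is the acid-catalysed acyl migration of 4-acylcyclohexa-2,5-dienones, as in the conversion of spiro-fused grisan-type acyl dienones into xanthones. The six-membered pyranone ring is closed by the new C4–C10 bond (bridging of the acyl carbon across C5–C10, a suprafacial 1,2-shift) while the C4–C5 bond of the five-membered ring opens, so the ring grows by one carbon without an open-chain stage. No stereocentre is created: C2 keeps its (S) configuration because none of its four bonds is involved, and the uncontrolled spiro centre C5 becomes the sp2 carbon C8a, so both epimers of 6 converge. The step needs migration to C10 and not to C6; C6 lies next to C7–Br, where the positive charge of the protonated dienone is less developed and where the migrated carbonyl would end up peri to bromine, so the shift should go to C10 and place bromine at C7 of the chromanone. In neat CF3CO2H the side-chain tertiary alcohol is held as its trifluoroacetate 7 (alcohol, cation and alkenes all drain to this ester), which the bicarbonate work-up cleaves.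

**Compound list**

1 | (S)-(+)-linalool, (3S)-3,7-dimethylocta-1,6-dien-3-ol | C=C[C@@](C)(O)CCC=C(C)C | starting material
2 | 2-bromo-4-iodophenol | Oc1ccc(I)cc1Br | starting material
3 | 2-bromo-4-[(1E,3S)-3-hydroxy-3,7-dimethylocta-1,6-dien-1-yl]phenol | Oc1ccc(/C=C/[C@@](C)(O)CCC=C(C)C)cc1Br | intermediate
4 | 2-bromo-4-[(3S)-1,3,7-trihydroxy-3,7-dimethyloctyl]phenol (both C1 epimers) | Oc1ccc(C(O)C[C@@](C)(O)CCCC(C)(C)O)cc1Br | intermediate
5 | (3S)-1-(3-bromo-4-hydroxyphenyl)-3,7-dihydroxy-3,7-dimethyloctan-1-one | Oc1ccc(C(=O)C[C@@](C)(O)CCCC(C)(C)O)cc1Br | intermediate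
6 | (2S)-7-bromo-2-(4-hydroxy-4-methylpentyl)-2-methyl-1-oxaspiro[4.5]deca-6,9-diene-4,8-dione (both C5 epimers) | O=C1C[C@@](C)(OC12C=CC(=O)C(Br)=C2)CCCC(C)(C)O | intermediate
7 | (2S)-7-bromo-6-hydroxy-2-methyl-2-[4-methyl-4-(trifluoroacetoxy)pentyl]chroman-4-one (not isolated) | O=C1C[C@@](C)(Oc2cc(Br)c(O)cc12)CCCC(C)(C)OC(=O)C(F)(F)F | intermediate
8 | (2S)-7-bromo-6-hydroxy-2-(4-hydroxy-4-methylpentyl)-2-methylchroman-4-one | CC(C)(O)CCC[C@@]1(C)CC(=O)c2cc(O)c(Br)cc2O1 | target

Total steps: 5. Longest linear sequence: 5 steps (1 or 2 → 8).

**Steps most likely to fail**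

1) Step 4. The two-electron oxidation of a phenol that is deactivated by the para-acyl group and the ortho-bromine may be too slow, so that the aryloxy-iodine species decomposes or the ketone is oxidised at its α-carbon before the ipso-etherification takes place. The fallback oxidises the phenol while it is still electron-rich: it sets out from 4, which carries a carbinol and not an acyl group at the para position. PhI(OAc)2 in (CF3)2CHOH with solid NaHCO3 at 0 °C should give the spirocyclic carbinol (2S)-7-bromo-4-hydroxy-2-(4-hydroxy-4-methylpentyl)-2-methyl-1-oxaspiro[4.5]deca-6,9-dien-8-one F1. Because this carbinol can fragment with re-aromatisation, it is oxidised at once with Dess–Martin periodinane (NaHCO3, CH2Cl2, 0 °C) to 6, where the fallback comes back to the route.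

2) Step 5. The cationic dienone may be diverted before the 1,2-shift: trifluoroacetate may add to the dienone, the C4–C5 bond may break with intermolecular capture of the acyl fragment, or the ring may open by retro-oxa-Michael cleavage with erosion of the C2 configuration. The fallback replaces the concerted shift by a stepwise cleavage and re-closure and sets out from 6. NaOMe (1.1 equiv) in MeOH at −20 °C should add to the C4 ketone and split the C4–C5 bond in a retro-Claisen cleavage driven by re-aromatisation, giving methyl (3S)-3-(3-bromo-4-hydroxyphenoxy)-7-hydroxy-3,7-dimethyloctanoate F2. LiOH in THF/H2O then gives (3S)-3-(3-bromo-4-hydroxyphenoxy)-7-hydroxy-3,7-dimethyloctanoic acid F3. Intramolecular Friedel–Crafts acylation through the mixed anhydride ((CF3CO)2O, CF3CO2H, 0 °C → rt) should close the pyranone ring ortho to the ether oxygen, at the carbon not flanked by bromine, and give (2S)-7-bromo-2-methyl-2-[4-methyl-4-(trifluoroacetoxy)pentyl]-4-oxochroman-6-yl trifluoroacetate F4. Aqueous NaHCO3/MeOH converts F4 into 8, where the fallback comes back to the route.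

3) Step 2. The free phenol may intercept the peroxyl radicals or be oxidised under the cobalt/O2 conditions, and hydration of the hindered styrenyl alkene may stay incomplete. The fallback avoids radicals and sets out from 3. Rhodium-catalysed hydroboration of the styrenyl alkene alone (catecholborane, [Rh(cod)2]BF4/dppb 2 mol %, THF, rt; then NaOH/H2O2) places boron at the benzylic carbon, leaves the trisubstituted alkene, and should give 2-bromo-4-[(3S)-1,3-dihydroxy-3,7-dimethyloct-6-en-1-yl]phenol F5. Activated MnO2 gives (3S)-1-(3-bromo-4-hydroxyphenyl)-3-hydroxy-3,7-dimethyloct-6-en-1-one F6, and PhI(OAc)2 in (CF3)2CHOH gives (2S)-7-bromo-2-methyl-2-(4-methylpent-3-en-1-yl)-1-oxaspiro[4.5]deca-6,9-diene-4,8-dione F7. In neat CF3CO2H, F7 should undergo the same ring expansion while the acid adds to the trisubstituted alkene in the Markovnikov sense, which gives 7 directly, where the fallback rejoins the route.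

**Further compounds**

F1 | step 4 | (2S)-7-bromo-4-hydroxy-2-(4-hydroxy-4-methylpentyl)-2-methyl-1-oxaspiro[4.5]deca-6,9-dien-8-one (epimers at C4 and C5) | OC1C[C@@](C)(OC12C=CC(=O)C(Br)=C2)CCCC(C)(C)O
F2 | step 5 | methyl (3S)-3-(3-bromo-4-hydroxyphenoxy)-7-hydroxy-3,7-dimethyloctanoate | COC(=O)C[C@@](C)(Oc1ccc(O)c(Br)c1)CCCC(C)(C)O
F3 | step 5 | (3S)-3-(3-bromo-4-hydroxyphenoxy)-7-hydroxy-3,7-dimethyloctanoic acid | OC(=O)C[C@@](C)(Oc1ccc(O)c(Br)c1)CCCC(C)(C)O
F4 | step 5 | (2S)-7-bromo-2-methyl-2-[4-methyl-4-(trifluoroacetoxy)pentyl]-4-oxochroman-6-yl trifluoroacetate | O=C1C[C@@](C)(Oc2cc(Br)c(OC(=O)C(F)(F)F)cc12)CCCC(C)(C)OC(=O)C(F)(F)F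
F5 | step 2 | 2-bromo-4-[(3S)-1,3-dihydroxy-3,7-dimethyloct-6-en-1-yl]phenol (both C1 epimers) | Oc1ccc(C(O)C[C@@](C)(O)CCC=C(C)C)cc1Br
F6 | step 2 | (3S)-1-(3-bromo-4-hydroxyphenyl)-3-hydroxy-3,7-dimethyloct-6-en-1-one | Oc1ccc(C(=O)C[C@@](C)(O)CCC=C(C)C)cc1Br
F7 | step 2 | (2S)-7-bromo-2-methyl-2-(4-methylpent-3-en-1-yl)-1-oxaspiro[4.5]deca-6,9-diene-4,8-dione (both C5 epimers) | O=C1C[C@@](C)(OC12C=CC(=O)C(Br)=C2)CCC=C(C)C
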